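Readings and results stem from a simulated flask on assumed constants; the scatter is artificial.

The target in this flask climbs steeply and then flattens, so what has to be found is the level it runs into and what stands beside it at the asked time.

| setting | autumn | flask |
|---|---|---|
| starting material | 0.28 M | 0.28 M |
| reagent | 0.42 M | 0.420 M |
| free catalyst | 1.7 mM | 1.7 mM |
| remark | the very flask that is asked about, followed so far |  |
| time |  | 20 h |

- autumn (time / h: target / %, starting material / %): 0.333: 17.7, 81.9; 0.667: 30.3, 71.1; 1.00: 36.9, 63.8; 2.00: 50.9, 49.2; 4.00: 59.3, 39.3

(each reading ± 0.5 percentage points)

- concentration of target at 20 h, in M
- concentration of starting material at 20 h, in M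

- what was read earlier has a scatter of 0.5 percentage points, one standard deviation

The autumn run is this flask followed so far. Target opens at 0.149 M/h over the first reading and slows to 0.0118 M/h between 2.00 h and 4.00 h. It crosses the falling starting material near 2.00 h, at 50.9 % against 49.2 %. Starting material is the limiting reagent, 0.28 M against 0.420 M of reagent, yet 39.3 % of it still stands at 4.00 h, so the slope has dropped well before the charge is used.

To find the level, a clock helps: the logarithm of the reagent-to-starting-material ratio divided by its charged value. Taking the step as first order in each, with the rate proportional to free catalyst, this clock advances with free catalyst. It reads 0.296 at 2.00 h and 0.415 at 4.00 h. If free catalyst loses a constant fraction per hour, their ratio less one is the fraction surviving 2.00 h, read here, with the scatter of the readings, as 40.4 %, a half-life of 1.53 h. On this reckoning the clock then tends to 0.496; this level is the clock ceiling, the reading of the clock once free catalyst has died away. Since 13.1 half-lives fit into 20 h, the flask should stand at its ceiling, which means 0.0956 M of starting material and, as the rest of the charge, 0.184 M of target.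

The forecast, reading the stall as “first-order catalyst death”, gave 0.19 M of target and 0.089 M of starting material, a little more target than this reckoning. The simulation gives 0.179 M of target and 0.101 M of starting material.

    starting material → decomposition product (k = 1.60 × 10⁻⁴ /h)
    free catalyst → spent catalyst A (k = 0.500 /h)
    2 free catalyst → spent catalyst B (k = 57.0 /M/h)
    starting material + reagent + free catalyst → target + free catalyst, rate k4*[starting material]*[reagent]*[free catalyst]/(1 + ([starting material]/sat4)) (0.260 M, k = 1900 /M²/h)

In this flask the making of target ran while free catalyst was there: 29.5 % of its charge stood at 2.00 h, when the step had 79 % of its turnover behind it, and 0.486 % at 10.0 h, when target stood at 63.8 %. Target then stayed level, with 36 % of the starting material and 57 % of the reagent present at 20.0 h, and the clock at 0.467, under the ceiling of 0.496. For the neighbour charged with 4.2 × 10⁻⁴ M of free catalyst, all else as in this flask, taking over the same half-life and scaling the ceiling with the catalyst charge gives 0.123, which means 0.201 M of starting material; that neighbour ends at 0.206 M, with 0.0728 M of target.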